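Ring A is numbered C1 (butanoyl-bearing), C2 (enol C–OH), C3 (quaternary, methyl and prenyl), C4 (enol C–OH), C5 (bridge-bearing), C6 (C=O); ring B is the arene. C2 and C4 are the same kind of carbon and differ only through the substituents on C1 and C5, so cutting ring bond C1–C6 unfolds ring A into an achiral, mirror-symmetric bis(β-keto thioester) chain through C3.
Retrosynthetic cuts, in order: the C5–CH2 bond of the methylene bridge (ring B leaves as the o-quinone methide of aspidinol); the CO–propyl bond of the ring A butanoyl group (back to a thioester); ring bond C1–C6 (Claisen); the two bonds from the C2 and C4 carbonyl carbons to malonate half-thioester units; the C3–prenyl bond.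
Forward: the open chain is assembled on methylmalonate, ring A is closed in one Dieckmann-type step, the butanoyl group is completed, and ring B (bought as 2,4,6-trihydroxytoluene and elaborated separately) is joined last through the CH2 bridge.
The only stereocenter, C3 (R), is created in the ring closure, where a chiral magnesium–bis(oxazoline) complex chooses between the two enantiotopic arms; it is quaternary, cannot enolise and is carried unchanged to the end.

Key step: step 5

Assumptions:
- Ring A compounds are drawn as the enol tautomer of the target SMILES; the tautomers interconvert and the descriptor R refers to this drawing.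
- The sense of induction of the magnesium complex cannot be deduced from precedent; the first run would show which ligand enantiomer gives the configuration drawn.
- 3-(Ethylsulfanyl)-3-oxopropanoic acid is taken as purchasable.

Step 1
Reactants: 1 dimethyl 2-methylmalonate; 2 1-bromo-3-methylbut-2-ene
Product: 3 dimethyl 2-methyl-2-(3-methylbut-2-enyl)malonate
Conditions: NaH (1.1 equiv), THF, 0 °C; then 2, 0 °C → rt
Reagents that add atoms: none
Why: Malonate alkylation (SN2) of the sodium enolate at the unsubstituted terminus of the primary allylic bromide; the product has no acidic C–H left, so over-alkylation is impossible.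

Step 2
Reactants: 3 dimethyl 2-methyl-2-(3-methylbut-2-enyl)malonate
Product: 4 2-methyl-2-(3-methylbut-2-enyl)malonic acid
Conditions: KOH (5 equiv), MeOH/H2O, reflux; then cold aq. HCl to pH 1
Reagents that add atoms: potassium hydroxide (supplies the two hydroxyl oxygens), SMILES [K+].[OH-]
Why: Ester saponification; a 2,2-disubstituted malonic acid does not decarboxylate at room temperature, so cold acidification should return the diacid intact.

Step 3
Reactants: 4 2-methyl-2-(3-methylbut-2-enyl)malonic acid
Product: 5 2-methyl-2-(3-methylbut-2-enyl)malonyl dichloride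
Conditions: 1-chloro-N,N,2-trimethylprop-1-en-1-amine (2.2 equiv), CH2Cl2, 0 °C → rt; solvent removed, used crude
Reagents that add atoms: 1-chloro-N,N,2-trimethylprop-1-en-1-amine (Ghosez's reagent), SMILES CC(C)=C(Cl)N(C)C
Why: Acid chloride formation with Ghosez's reagent is neutral and gives only an amide by-product, so no HCl is present to add across the prenyl double bond.

Step 4
Reactants: 5 2-methyl-2-(3-methylbut-2-enyl)malonyl dichloride; 6 3-(ethylsulfanyl)-3-oxopropanoic acid
Product: 8 S,S-diethyl 4-methyl-4-(3-methylbut-2-enyl)-3,5-dioxoheptanebis(thioate) (achiral), via magnesium bis(acylmalonate) 7 (not isolated)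
Conditions: 6 (4.4 equiv), MgCl2 (4.4 equiv), Et3N (8.8 equiv), MeCN/THF, 0 °C; then 5, 0 °C → rt; 1 M HCl, rt
Reagents that add atoms: none
Why: Decarboxylative Claisen acylation of a magnesium malonate half-thioester at each acyl chloride; the chelated acylmalonate 7 should stay inert until acidification releases CO2 and gives the two β-keto thioester arms.

Step 5
Reactants: 8 S,S-diethyl 4-methyl-4-(3-methylbut-2-enyl)-3,5-dioxoheptanebis(thioate)
Product: 9 S-ethyl (R)-2,4-dihydroxy-3-methyl-3-(3-methylbut-2-enyl)-6-oxocyclohexa-1,4-diene-1-carbothioate
Conditions: Mg(OTf)2 (20 mol %), enantiopure Ph-box [2,2'-(propane-2,2-diyl)bis(4-phenyl-4,5-dihydrooxazole)] (22 mol %) of the sense that gives (R)-9, 2,6-lutidine (1.2 equiv), 4 Å MS, CH2Cl2, −20 °C → 0 °C; cold aq. citric acid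
Reagents that add atoms: none
Why: Proposed new method: the divalent magnesium–bis(oxazoline) complex should bind one β-keto thioester arm of 8 as a six-membered chelate, acidifying its methylene enough for the weak base 2,6-lutidine to enolise it, and the enolate carbon then adds to the thioester carbonyl of the other, still neutral arm; loss of ethanethiolate and immediate deprotonation of the acyl-trione make the closure irreversible. The closest known reaction types are magnesium halide–amine soft-enolisation Claisen acylations of thioesters and catalytic enantioselective desymmetrising aldol cyclisations of prochiral triketones; an enantiotopic-group-selective Claisen closure of this kind is not established. Ring A closes through bond C1–C6 in a 6-exo-trig acyl substitution, a 6-(enolendo)-exo-trig process in enolate terms and allowed by Baldwin's rules, whereas the only carbocyclic alternatives would be four-membered. The new quaternary stereocenter C3 is under catalyst control: the phenyl groups of the ligand must tell the methyl from the prenyl group on the central carbon in a chair-like transition state and so decide which arm is the nucleophile and which the electrophile. The step needs enantiotopic-arm selectivity and C- over O-acylation: the mirror symmetry of 8 makes the catalyst the only source of differentiation, the weak base keeps uncomplexed substrate from closing in a racemic background reaction, and the chelated magnesium enolate reacts at carbon and so disfavours lactonisation to a pyranone. The surviving thioester marks C1 for the butanoyl group and leaves C5 free for the bridge.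

Step 6
Reactants: 9 S-ethyl (R)-2,4-dihydroxy-3-methyl-3-(3-methylbut-2-enyl)-6-oxocyclohexa-1,4-diene-1-carbothioate
Product: 11 (R)-2-butanoyl-3,5-dihydroxy-4-methyl-4-(3-methylbut-2-enyl)cyclohexa-2,5-dien-1-one, via bis(trimethylsilyl) enol ether 10 (not isolated)
Conditions: BSA (2.5 equiv), CH2Cl2, rt, then evaporation; n-PrZnBr (0.5 M in THF, 2.5 equiv), PdCl2(PPh3)2 (5 mol %), toluene/THF, rt; aq. citric acid, 0 °C
Reagents that add atoms: propylzinc bromide, SMILES CCC[Zn]Br; N,O-bis(trimethylsilyl)acetamide, SMILES CC(=N[Si](C)(C)C)O[Si](C)(C)C (adds the silyl groups of 10 only)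
Why: Fukuyama ketone synthesis (insertion of zerovalent palladium into the C(acyl)–S bond, propyl transfer from zinc, reductive elimination) run on the transiently bis-silylated compound so that no acidic enol proton quenches the organozinc; any silyl regioisomer of 10 converges on 11 when the silyl groups fall off on acidic work-up, and C3 is not touched.

Step 7
Reactants: 12 2,4,6-trihydroxytoluene
Product: 13 1-(2,4,6-trihydroxy-3-methylphenyl)butan-1-one
Conditions: butanoyl chloride (1.05 equiv), AlCl3 (3 equiv), PhNO2/CH2Cl2, 0 °C → 40 °C; ice/aq. HCl
Reagents that add atoms: butanoyl chloride, SMILES CCCC(Cl)=O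
Why: Friedel–Crafts acylation of the phloroglucinol nucleus; the two free ring positions of 12 are equivalent and the first acyl group deactivates the ring towards a second.

Step 8
Reactants: 13 1-(2,4,6-trihydroxy-3-methylphenyl)butan-1-one
Product: 14 1-(2,6-dihydroxy-4-methoxy-3-methylphenyl)butan-1-one (aspidinol)
Conditions: Me2SO4 (1.0 equiv), K2CO3 (1.0 equiv), acetone, rt
Reagents that add atoms: dimethyl sulfate, SMILES COS(=O)(=O)OC
Why: Williamson-type O-methylation with one equivalent of base and reagent should select the 4-hydroxyl, which is para to the ketone (the most acidic phenol) and, unlike the two ortho hydroxyls, is not engaged with the butanoyl carbonyl.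

Step 9
Reactants: 14 1-(2,6-dihydroxy-4-methoxy-3-methylphenyl)butan-1-one
Product: 15 1-[3-[(dimethylamino)methyl]-2,6-dihydroxy-4-methoxy-5-methylphenyl]butan-1-one
Conditions: aq. Me2NH (40%), aq. CH2O (37%), EtOH, 0 °C → rt
Reagents that add atoms: formaldehyde, SMILES C=O; dimethylamine, SMILES CNC
Why: Phenolic Mannich reaction at the single unsubstituted ring position of 14, with excess amine suppressing diarylmethane formation.

Step 10
Reactants: 11 (R)-2-butanoyl-3,5-dihydroxy-4-methyl-4-(3-methylbut-2-enyl)cyclohexa-2,5-dien-1-one; 15 1-[3-[(dimethylamino)methyl]-2,6-dihydroxy-4-methoxy-5-methylphenyl]butan-1-one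
Product: 17 (R)-2-butanoyl-6-[(3-butanoyl-2,4-dihydroxy-6-methoxy-5-methylphenyl)methyl]-3,5-dihydroxy-4-methyl-4-(3-methylbut-2-enyl)cyclohexa-2,5-dien-1-one (target CNP0219644.1), via o-quinone methide 16 (not isolated)
Conditions: 11 (1.0 equiv), 15 (1.1 equiv), 1,4-dioxane, 90 °C, N2; dilute aq. citric acid wash
Reagents that add atoms: none
Why: Loss of dimethylamine from the ortho-hydroxybenzylamine, helped by proton transfer from the acidic trione, gives o-quinone methide 16, which is captured by the enolic C5 of ring A (its only free nucleophilic carbon) in a Michael addition with rearomatisation of ring B, the established way to methylene-bridged acylphloroglucinol dimers; quaternary C3 cannot epimerise.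

Compound list
1 | dimethyl 2-methylmalonate | COC(=O)C(C)C(=O)OC | starting material
2 | 1-bromo-3-methylbut-2-ene | CC(C)=CCBr | starting material
3 | dimethyl 2-methyl-2-(3-methylbut-2-enyl)malonate | COC(=O)C(C)(CC=C(C)C)C(=O)OC | intermediate
4 | 2-methyl-2-(3-methylbut-2-enyl)malonic acid | OC(=O)C(C)(CC=C(C)C)C(O)=O | intermediate
5 | 2-methyl-2-(3-methylbut-2-enyl)malonyl dichloride | ClC(=O)C(C)(CC=C(C)C)C(Cl)=O | intermediate
6 | 3-(ethylsulfanyl)-3-oxopropanoic acid | CCSC(=O)CC(O)=O | starting material
7 | 2,6-bis(ethylsulfanylcarbonyl)-4-methyl-4-(3-methylbut-2-enyl)-3,5-dioxoheptanedioic acid (magnesium salt in the flask, drawn as the free diacid; methine centers undefined) | CCSC(=O)C(C(O)=O)C(=O)C(C)(CC=C(C)C)C(=O)C(C(O)=O)C(=O)SCC | intermediate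
8 | S,S-diethyl 4-methyl-4-(3-methylbut-2-enyl)-3,5-dioxoheptanebis(thioate) (achiral) | CCSC(=O)CC(=O)C(C)(CC=C(C)C)C(=O)CC(=O)SCC | intermediate
9 | S-ethyl (R)-2,4-dihydroxy-3-methyl-3-(3-methylbut-2-enyl)-6-oxocyclohexa-1,4-diene-1-carbothioate | CCSC(=O)C1=C(O)[C@](C)(CC=C(C)C)C(O)=CC1=O | intermediate
10 | S-ethyl (R)-3-methyl-3-(3-methylbut-2-enyl)-6-oxo-2,4-bis(trimethylsilyloxy)cyclohexa-1,4-diene-1-carbothioate | CCSC(=O)C1=C(O[Si](C)(C)C)[C@](C)(CC=C(C)C)C(O[Si](C)(C)C)=CC1=O | intermediate
11 | (R)-2-butanoyl-3,5-dihydroxy-4-methyl-4-(3-methylbut-2-enyl)cyclohexa-2,5-dien-1-one | CCCC(=O)C1=C(O)[C@](C)(CC=C(C)C)C(O)=CC1=O | intermediate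
12 | 2,4,6-trihydroxytoluene | Cc1c(O)cc(O)cc1O | starting material
13 | 1-(2,4,6-trihydroxy-3-methylphenyl)butan-1-one | CCCC(=O)c1c(O)cc(O)c(C)c1O | intermediate
14 | 1-(2,6-dihydroxy-4-methoxy-3-methylphenyl)butan-1-one (aspidinol) | CCCC(=O)c1c(O)cc(OC)c(C)c1O | intermediate
15 | 1-[3-[(dimethylamino)methyl]-2,6-dihydroxy-4-methoxy-5-methylphenyl]butan-1-one | CCCC(=O)c1c(O)c(CN(C)C)c(OC)c(C)c1O | intermediate
16 | 2-butanoyl-3-hydroxy-5-methoxy-4-methyl-6-methylidenecyclohexa-2,4-dien-1-one | C=C1C(=O)C(C(=O)CCC)=C(O)C(C)=C1OC | intermediate
17 | (R)-2-butanoyl-6-[(3-butanoyl-2,4-dihydroxy-6-methoxy-5-methylphenyl)methyl]-3,5-dihydroxy-4-methyl-4-(3-methylbut-2-enyl)cyclohexa-2,5-dien-1-one | CCCC(=O)C1=C(O)[C@](C)(CC=C(C)C)C(O)=C(Cc2c(O)c(C(=O)CCC)c(O)c(C)c2OC)C1=O | target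

Total step count: 10. Longest linear sequence: 7 steps (steps 1–6 and 10); the ring B branch (steps 7–9) joins at step 10.

Steps most likely to fail

Step 5. The catalyst may discriminate poorly between the enantiotopic arms, an uncatalysed racemic closure or O-acylation to a pyranone may compete, and the acidic product may bind magnesium and stop turnover. Fallback: setting out from 8, an achiral soft-enolisation Claisen closure (MgBr2·OEt2, i-Pr2NEt, CH2Cl2), the classical cyclisation of 3,5-dioxo esters to filicinic-acid-type triones, would give racemic S-ethyl 2,4-dihydroxy-3-methyl-3-(3-methylbut-2-enyl)-6-oxocyclohexa-1,4-diene-1-carbothioate F1. Preparative chromatography on an amylose carbamate chiral stationary phase (supercritical CO2/MeOH with an acidic modifier) would then supply the R enantiomer, and the route is rejoined at 9.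

Step 6. Incomplete silylation may let enol protons quench the organozinc, oxidative addition into the hindered, electron-rich enone thioester may be slow, and the silyl groups may be lost before coupling. Fallback: setting out from 9, silver trifluoroacetate-promoted exchange of the thioester with N,O-dimethylhydroxylamine (AgO2CCF3, MeNHOMe·HCl, Et3N, THF, rt; the silver-assisted aminolysis of β-keto thioesters through an acylketene) would give the Weinreb amide (R)-2,4-dihydroxy-N-methoxy-N,3-dimethyl-3-(3-methylbut-2-enyl)-6-oxocyclohexa-1,4-diene-1-carboxamide F2. Excess n-PrMgCl (THF, −20 °C → 0 °C; the first equivalents deprotonate the enols, the next adds to the chelated amide) and acidic work-up would then rejoin the route at 11.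

Step 4. The mono-acylated intermediate may close onto the remaining acyl chloride (cyclic anhydride or enol lactone) before the second malonate unit arrives, and the half-thioester may decarboxylate before it is acylated. Fallback: setting out from 5, C-acylation of two equivalents of Meldrum's acid (pyridine, CH2Cl2, 0 °C) would give the bis(acyl Meldrum's acid) 5,5'-[1,3-dihydroxy-2-methyl-2-(3-methylbut-2-enyl)propane-1,3-diylidene]bis(2,2-dimethyl-1,3-dioxane-4,6-dione) F3. Thermolysis with ethanethiol (toluene, sealed vessel, 90 °C; acylketene capture) would then rejoin the route at 8.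

Further compounds
F1 | step 5 | racemic S-ethyl 2,4-dihydroxy-3-methyl-3-(3-methylbut-2-enyl)-6-oxocyclohexa-1,4-diene-1-carbothioate | CCSC(=O)C1=C(O)C(C)(CC=C(C)C)C(O)=CC1=O
F2 | step 6 | (R)-2,4-dihydroxy-N-methoxy-N,3-dimethyl-3-(3-methylbut-2-enyl)-6-oxocyclohexa-1,4-diene-1-carboxamide | CON(C)C(=O)C1=C(O)[C@](C)(CC=C(C)C)C(O)=CC1=O
F3 | step 4 | 5,5'-[1,3-dihydroxy-2-methyl-2-(3-methylbut-2-enyl)propane-1,3-diylidene]bis(2,2-dimethyl-1,3-dioxane-4,6-dione) | CC1(C)OC(=O)C(C(=O)O1)=C(O)C(C)(CC=C(C)C)C(O)=C1C(=O)OC(C)(C)OC1=O
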